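**Plan**
- Retrosynthesis: cut the C4–O–C6' ether between the two isochromanone halves (Mitsunobu, inversion), so both halves come from one monomer 12; take C4–OH of 12 back to the C4 ketone 11; then cut C1–C8a and C4–C4a together, back to an aryne, a dithiane acyl-anion carrying C4/C3/CH3, and CO2.
- Enabling feature: the lactone carbonyl C1 and the carbinol C4 sit on adjacent benzene carbons C8a and C4a, and C8a is flanked by the C8 oxygen. An aryne across C4a–C8a is polarised by that oxygen, so a carbon nucleophile enters at C4a and the carbanion left at C8a takes up CO2.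
- Forward order: the benzene ring is bought (2-methoxyresorcinol); the lactone ring is formed in the key step; the two bicycles are joined last through the ether oxygen.
- Helpers: the dithiane is the umpoled C4, keeps C4 oxygen-free so that only the six-membered lactone can close, and is later unmasked to the ketone; benzyl and TBS groups come off at the end.
- Stereochemistry: C3 and C4 of both halves are set together by Ru-catalysed asymmetric transfer hydrogenation with dynamic kinetic resolution of 11 (cis, 3R,4R); C4 of the ether-bearing half is inverted to S in the Mitsunobu coupling.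

Key step: step 4

Remark on the chemistry: C3 of ketone 11 is configurationally labile (its enol is a 4-hydroxyisocoumarin), so 6, 10 and 11 are carried as racemates and all stereochemistry is introduced from step 6 on.

Step 1
Reactants: 1 2-methoxybenzene-1,3-diol
Product: 2 1,3-bis(benzyloxy)-2-methoxybenzene
Conditions: BnBr, K2CO3, DMF, rt to 50 °C
Reagents that add atoms: benzyl bromide (BrCc1ccccc1)
Why: Williamson etherification of both phenols; the benzyl ethers tolerate the organolithium, iodine(III) and Ru–H steps that follow.

Step 2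
Reactants: 2 1,3-bis(benzyloxy)-2-methoxybenzene
Product: 3 1,3-bis(benzyloxy)-4-chloro-2-methoxybenzene
Conditions: NCS (1.05 equiv), DMF, rt
Reagents that add atoms: N-chlorosuccinimide (ClN1C(=O)CCC1=O)
Why: Electrophilic aromatic chlorination at the position ortho to one benzyloxy group and para to the other (the two such positions are equivalent by symmetry); chloride is chosen over bromide so that no halogen–lithium exchange can compete in step 4.

Step 3
Reactants: 4 1,3-dithiane; 5 acetaldehyde
Product: 6 rac-1-(1,3-dithian-2-yl)ethan-1-ol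
Conditions: n-BuLi, THF, −30 °C; then 5, −78 °C; H2O
Reagents that add atoms: none
Why: Corey–Seebach addition of 2-lithio-1,3-dithiane to the aldehyde; the new carbinol centre is left racemic because it is equilibrated after step 5.

Step 4
Reactants: 3 1,3-bis(benzyloxy)-4-chloro-2-methoxybenzene; 6 rac-1-(1,3-dithian-2-yl)ethan-1-ol
Product: 10 rac-6,8-bis(benzyloxy)-7-methoxy-3-methylspiro[isochromane-4,2'-[1,3]dithian]-1-one, via aryne 7 (not isolated), via aryllithium 8 (not isolated), via hydroxy acid 9 (not isolated)
Conditions: 6 (2.3 equiv), n-BuLi (4.6 equiv), THF, −78 to 0 °C; add 3, −78 to 0 °C; CO2 (g), −78 °C to rt; aq. HCl; then TsOH·H2O (cat.), PhMe, 60 °C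
Reagents that add atoms: carbon dioxide (O=C=O)
Why: Doubly lithiated 6 (alkoxide plus C2 carbanion) first removes the ring proton next to chlorine in 3, and loss of LiCl gives aryne 7 with its triple bond across the future C4a and C8a; a second molecule adds through its dithiane carbon to the aryne carbon remote from the neighbouring benzyloxy group (future C4a), leaving aryllithium 8 at the carbon flanked by that oxygen (future C8a), which is carboxylated by CO2 and, after acidification, closes onto the C3 hydroxyl. The closest known reaction type is the three-component aryne coupling (organolithium addition to a 3-alkoxybenzyne, then electrophilic capture of the ortho-alkoxy aryllithium, here with CO2), combined with Corey–Seebach acyl-anion chemistry. The lactone ring closes by 6-exo-trig acyl substitution of the C3 hydroxyl on the new carboxyl group; a five-membered phthalide cannot compete because C4 carries sulfur, not oxygen. No stereocentre is controlled here: C3 stays racemic and is corrected in step 6. The step needs regioselective addition to the aryne and C- over O-attack: the inductive (bond-angle distortion) effect of the C8 oxygen directs the nucleophile to C4a and stabilises the C8a anion, the dithiane carbanion is far more nucleophilic than the lithium alkoxide, and the absence of any amine keeps 8 from being protonated before CO2 arrives.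

Step 5
Reactants: 10 rac-6,8-bis(benzyloxy)-7-methoxy-3-methylspiro[isochromane-4,2'-[1,3]dithian]-1-one
Product: 11 rac-6,8-bis(benzyloxy)-7-methoxy-3-methylisochromane-1,4-dione
Conditions: PhI(OCOCF3)2 (1.5 equiv), MeCN–H2O (9:1), 0 °C to rt
Reagents that add atoms: water (O)
Why: Oxidative dethioketalisation with iodine(III): sulfur is oxidised, water adds to the thionium ion and the aryl ketone is released, while benzyl ethers and the lactone should be untouched.

Step 6
Reactants: 11 rac-6,8-bis(benzyloxy)-7-methoxy-3-methylisochromane-1,4-dione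
Product: 12 (3R,4R)-6,8-bis(benzyloxy)-4-hydroxy-7-methoxy-3-methylisochroman-1-one
Conditions: RuCl[(S,S)-TsDPEN](p-cymene) (2 mol%), HCO2H–Et3N (5:2), DMF, 30 °C
Reagents that add atoms: none
Why: Noyori–Ikariya asymmetric transfer hydrogenation with dynamic kinetic resolution: C3 equilibrates through the 4-hydroxyisocoumarin enol, the (S,S) catalyst should deliver hydride to the carbonyl face that gives 4R (same sense as for 1-tetralone and 4-chromanone), and the enantiomer whose C3 methyl lies anti to the incoming hydride reacts faster, so the cis (3R,4R) alcohol is expected.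

Step 7
Reactants: 12 (3R,4R)-6,8-bis(benzyloxy)-4-hydroxy-7-methoxy-3-methylisochroman-1-one
Product: 13 (3R,4R)-6,8-bis(benzyloxy)-4-[(tert-butyldimethylsilyl)oxy]-7-methoxy-3-methylisochroman-1-one
Conditions: TBSOTf, 2,6-lutidine, CH2Cl2, −40 to 0 °C
Reagents that add atoms: tert-butyldimethylsilyl triflate (CC(C)(C)[Si](C)(C)OS(=O)(=O)C(F)(F)F)
Why: Silylation of the hindered secondary benzylic alcohol with a silyl triflate and a weak hindered base, which should avoid lactone migration to O4; no stereocentre is touched.

Step 8
Reactants: 13 (3R,4R)-6,8-bis(benzyloxy)-4-[(tert-butyldimethylsilyl)oxy]-7-methoxy-3-methylisochroman-1-one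
Product: 14 (3R,4R)-4-[(tert-butyldimethylsilyl)oxy]-6,8-dihydroxy-7-methoxy-3-methylisochroman-1-one
Conditions: H2 (1 atm), 10% Pd/C, EtOAc, rt
Reagents that add atoms: none
Why: Hydrogenolysis of the two aryl benzyl ethers; the benzylic silyl ether and the lactone should survive in a non-protic solvent.

Step 9
Reactants: 12 (3R,4R)-6,8-bis(benzyloxy)-4-hydroxy-7-methoxy-3-methylisochroman-1-one (second portion); 14 (3R,4R)-4-[(tert-butyldimethylsilyl)oxy]-6,8-dihydroxy-7-methoxy-3-methylisochroman-1-one
Product: 15 (3R,4S)-6,8-bis(benzyloxy)-4-({(3R,4R)-4-[(tert-butyldimethylsilyl)oxy]-8-hydroxy-7-methoxy-3-methyl-1-oxoisochroman-6-yl}oxy)-7-methoxy-3-methylisochroman-1-one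
Conditions: PPh3, DIAD, THF–PhMe, 0 °C to rt
Reagents that add atoms: none
Why: Mitsunobu etherification: the more acidic, non-chelated C6 phenol of 14 (para to the lactone carbonyl) attacks the alkoxyphosphonium of 12 in an SN2 step from the face anti to the leaving oxygen and the cis C3 methyl, inverting C4 to S and giving the trans ether, while the C8 phenol stays hydrogen-bonded to the lactone carbonyl.

Step 10
Reactants: 15 (3R,4S)-6,8-bis(benzyloxy)-4-({(3R,4R)-4-[(tert-butyldimethylsilyl)oxy]-8-hydroxy-7-methoxy-3-methyl-1-oxoisochroman-6-yl}oxy)-7-methoxy-3-methylisochroman-1-one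
Product: 17 (3R,4S)-4-{[(3R,4R)-4,8-dihydroxy-7-methoxy-3-methyl-1-oxoisochroman-6-yl]oxy}-6,8-dihydroxy-7-methoxy-3-methylisochroman-1-one (target), via silyl ether 16 (not isolated)
Conditions: H2 (1 atm), 10% Pd/C, EtOAc, rt; filter; then HF·pyridine, THF–pyridine, 0 °C to rt
Reagents that add atoms: none
Why: Hydrogenolysis should remove the two primary O-benzyl groups much faster than the hindered secondary benzylic aryl ether (as in debenzylation of benzyl-protected flavans), and HF·pyridine then cleaves the silyl ether under non-basic conditions that avoid lactone migration to the freed C4 hydroxyl; no stereocentre is touched.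

**Compound list**
1 | 2-methoxybenzene-1,3-diol | COc1c(O)cccc1O | starting material
2 | 1,3-bis(benzyloxy)-2-methoxybenzene | COc1c(OCc2ccccc2)cccc1OCc1ccccc1 | intermediate
3 | 1,3-bis(benzyloxy)-4-chloro-2-methoxybenzene | COc1c(OCc2ccccc2)ccc(Cl)c1OCc1ccccc1 | intermediate
4 | 1,3-dithiane | C1CSCSC1 | starting material
5 | acetaldehyde | CC=O | starting material
6 | rac-1-(1,3-dithian-2-yl)ethan-1-ol | CC(O)C1SCCCS1 | intermediate
7 | 3,5-bis(benzyloxy)-4-methoxy-1,2-didehydrobenzene (aryne) | COC1=C(OCc2ccccc2)C#CC=C1OCc1ccccc1 | intermediate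
8 | [2,4-bis(benzyloxy)-6-{2-[1-(lithiooxy)ethyl]-1,3-dithian-2-yl}-3-methoxyphenyl]lithium | [Li]c1c(OCc2ccccc2)c(OC)c(OCc2ccccc2)cc1C1(SCCCS1)C(C)O[Li] | intermediate
9 | rac-2,4-bis(benzyloxy)-6-[2-(1-hydroxyethyl)-1,3-dithian-2-yl]-3-methoxybenzoic acid | OC(=O)c1c(OCc2ccccc2)c(OC)c(OCc2ccccc2)cc1C1(SCCCS1)C(C)O | intermediate
10 | rac-6,8-bis(benzyloxy)-7-methoxy-3-methylspiro[isochromane-4,2'-[1,3]dithian]-1-one | CC1OC(=O)c2c(OCc3ccccc3)c(OC)c(OCc3ccccc3)cc2C12SCCCS2 | intermediate
11 | rac-6,8-bis(benzyloxy)-7-methoxy-3-methylisochromane-1,4-dione | CC1OC(=O)c2c(OCc3ccccc3)c(OC)c(OCc3ccccc3)cc2C1=O | intermediate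
12 | (3R,4R)-6,8-bis(benzyloxy)-4-hydroxy-7-methoxy-3-methylisochroman-1-one | COc1c(OCc2ccccc2)cc2c(c1OCc1ccccc1)C(=O)O[C@H](C)[C@@H]2O | intermediate
13 | (3R,4R)-6,8-bis(benzyloxy)-4-[(tert-butyldimethylsilyl)oxy]-7-methoxy-3-methylisochroman-1-one | COc1c(OCc2ccccc2)cc2c(c1OCc1ccccc1)C(=O)O[C@H](C)[C@@H]2O[Si](C)(C)C(C)(C)C | intermediate
14 | (3R,4R)-4-[(tert-butyldimethylsilyl)oxy]-6,8-dihydroxy-7-methoxy-3-methylisochroman-1-one | COc1c(O)cc2c(c1O)C(=O)O[C@H](C)[C@@H]2O[Si](C)(C)C(C)(C)C | intermediate
15 | (3R,4S)-6,8-bis(benzyloxy)-4-({(3R,4R)-4-[(tert-butyldimethylsilyl)oxy]-8-hydroxy-7-methoxy-3-methyl-1-oxoisochroman-6-yl}oxy)-7-methoxy-3-methylisochroman-1-one | COc1c(OCc2ccccc2)cc2c(c1OCc1ccccc1)C(=O)O[C@H](C)[C@H]2Oc1cc2c(c(O)c1OC)C(=O)O[C@H](C)[C@@H]2O[Si](C)(C)C(C)(C)C | intermediate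
16 | (3R,4S)-4-({(3R,4R)-4-[(tert-butyldimethylsilyl)oxy]-8-hydroxy-7-methoxy-3-methyl-1-oxoisochroman-6-yl}oxy)-6,8-dihydroxy-7-methoxy-3-methylisochroman-1-one | COc1c(O)cc2c(c1O)C(=O)O[C@H](C)[C@H]2Oc1cc2c(c(O)c1OC)C(=O)O[C@H](C)[C@@H]2O[Si](C)(C)C(C)(C)C | intermediate
17 | (3R,4S)-4-{[(3R,4R)-4,8-dihydroxy-7-methoxy-3-methyl-1-oxoisochroman-6-yl]oxy}-6,8-dihydroxy-7-methoxy-3-methylisochroman-1-one | COc1c(O)cc2c(c1O)C(=O)O[C@H](C)[C@H]2Oc1cc2c(c(O)c1OC)C(=O)O[C@H](C)[C@@H]2O | target

**Totals**
Total step count: 10. Longest linear sequence: 9 steps (1, 2, 4, 5, 6, 7, 8, 9, 10); step 3 is a one-step side branch, and 12 is used twice (as the alcohol in step 9 and as the source of 14).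

**Three steps most likely to fail**

Step 4. The doubly lithiated dithiane alcohol may not work as both base and nucleophile: aryne formation may be slow, deprotonation next to a benzyloxy group may compete, or the aryllithium may be protonated before CO2 capture, so that no carboxylated adduct forms. The fallback installs the two ring carbons one at a time by directed metalation, setting out from 2. Bromination with NBS should give 1,3-bis(benzyloxy)-4-bromo-2-methoxybenzene F1. Bromine–lithium exchange with n-BuLi at −78 °C and quenching with methyl chloroformate should give methyl 2,4-bis(benzyloxy)-3-methoxybenzoate F2. Ester-directed magnesiation of the only free ortho position with TMPMgCl·LiCl, transmetalation to copper and acylation with racemic 2-[(tert-butyldimethylsilyl)oxy]propanoyl chloride should give methyl 2,4-bis(benzyloxy)-6-{2-[(tert-butyldimethylsilyl)oxy]propanoyl}-3-methoxybenzoate F3. Desilylation with HF·pyridine and acid-catalysed lactonisation in warm toluene should then close the six-membered lactone onto the ester and return to the route at 11.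

Step 9. The activated benzylic alcohol may eliminate toward the 3-methylisocoumarin, or ionise with loss of the clean inversion, or the two hindered partners may simply couple too slowly. The fallback separates activation from displacement, setting out from 12. Treatment with methanesulfonic anhydride and triethylamine at low temperature should give (3R,4R)-6,8-bis(benzyloxy)-7-methoxy-3-methyl-1-oxoisochroman-4-yl methanesulfonate F6. The pre-formed caesium C6-phenoxide of 14 (Cs2CO3, DMF, 0 °C) should then displace it with inversion and return to the route at 15.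

Step 6. Equilibration of C3 may be slower than hydride transfer, so that diastereo- and enantioselectivity erode, or the product may begin to migrate its lactone to O4 in the amine-containing medium. The fallback replaces catalyst control by substrate control plus resolution, setting out from 11. Reduction with NaBH4/CeCl3 in MeOH at −78 °C should give mainly racemic cis-6,8-bis(benzyloxy)-4-hydroxy-7-methoxy-3-methylisochroman-1-one F4 by hydride attack anti to the C3 methyl, with any trans isomer removed by chromatography. Lipase-catalysed acylation (Burkholderia cepacia lipase, vinyl acetate, MTBE) is then expected to acetylate the (3S,4S) enantiomer to (3S,4S)-6,8-bis(benzyloxy)-7-methoxy-3-methyl-1-oxoisochroman-4-yl acetate F5 and leave the (3R,4R) alcohol, which is 12; at most half of the material is recovered this way.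

Further compounds
F1 | step 4 | 1,3-bis(benzyloxy)-4-bromo-2-methoxybenzene | COc1c(OCc2ccccc2)ccc(Br)c1OCc1ccccc1
F2 | step 4 | methyl 2,4-bis(benzyloxy)-3-methoxybenzoate | COC(=O)c1ccc(OCc2ccccc2)c(OC)c1OCc1ccccc1
F3 | step 4 | rac-methyl 2,4-bis(benzyloxy)-6-{2-[(tert-butyldimethylsilyl)oxy]propanoyl}-3-methoxybenzoate | COC(=O)c1c(OCc2ccccc2)c(OC)c(OCc2ccccc2)cc1C(=O)C(C)O[Si](C)(C)C(C)(C)C
F4 | step 6 | rac-cis-6,8-bis(benzyloxy)-4-hydroxy-7-methoxy-3-methylisochroman-1-one (both enantiomers) | COc1c(OCc2ccccc2)cc2c(c1OCc1ccccc1)C(=O)O[C@H](C)[C@@H]2O.COc1c(OCc2ccccc2)cc2c(c1OCc1ccccc1)C(=O)O[C@@H](C)[C@H]2O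
F5 | step 6 | (3S,4S)-6,8-bis(benzyloxy)-7-methoxy-3-methyl-1-oxoisochroman-4-yl acetate | COc1c(OCc2ccccc2)cc2c(c1OCc1ccccc1)C(=O)O[C@@H](C)[C@H]2OC(C)=O
F6 | step 9 | (3R,4R)-6,8-bis(benzyloxy)-7-methoxy-3-methyl-1-oxoisochroman-4-yl methanesulfonate | COc1c(OCc2ccccc2)cc2c(c1OCc1ccccc1)C(=O)O[C@H](C)[C@@H]2OS(C)(=O)=O
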